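Slowness is the first thing on the board: the alder run, which is the asked flask followed so far, is slowing by its last reading. Is it merely late, or is it going to stop?

common to all: left-handed substrate 0.10 M; right-handed substrate 0.10 M

| charge | partner | precatalyst | remark | time |
|---|---|---|---|---|
| alder | 0.30 M | 5 mM | the very flask that is asked about, followed so far |  |
| cedar | 0.60 M | 5 mM | run made earlier |  |
| flask | 0.300 M | 5.0 mM |  | 12 h |

alder run (percent of the left-handed substrate and right-handed substrate together charged)

| time / min | right-handed substrate / % | left-handed substrate / % | left-handed product / % |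
|---|---|---|---|
| 20.0 | 47.2 | 42.8 | 5.6 |
| 40.0 | 42.0 | 35.9 | 10.9 |
| 60.0 | 39.1 | 31.3 | 15.1 |
| 80.0 | 36.5 | 28.5 | 18.2 |
| 120 | 33.9 | 23.1 | 22.6 |

cedar run (percent of the left-handed substrate and right-handed substrate together charged)

| time / h | right-handed substrate / % | left-handed substrate / % | left-handed product / % |
|---|---|---|---|
| 0.417 | 39.7 | 33.0 | 14.5 |
| 0.667 | 35.8 | 27.1 | 19.5 |
| 1.00 | 32.6 | 21.3 | 22.6 |
| 2.00 | 27.9 | 15.8 | 27.9 |
| 3.00 | 26.7 | 15.4 | 28.5 |
| 5.00 | 26.5 | 15.3 | 29.9 |

(standard deviation of a reading: 0.5 percentage points)

1. whether the excess of right-handed substrate over left-handed substrate among what is left of the two reaches 80% by 12 h (yes / no)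
2. the highest excess of right-handed substrate over left-handed substrate among what is left of the two up to 12 h

*What does the cedar run do?* Between 3.00 h and 5.00 h it barely moves: left-handed substrate reads 15.4%, then 15.3%. The mirror-image substrates stand unequal, right-handed at 26.5%, so I read this as a catalyst that has quit, not as an equilibrium.

*Quit by the clock?* Take cedar's final conversion, 58.2%. Alder has half cedar's partner, and its conversion at 120 min, 43.0%, sits close to cedar's 46.1% at 1.00 h. If the catalyst lasted the same hours in both and the rate followed the partner, the alder run should have stopped near 29.1%, yet it is already past that.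

*Then count its life how?* In turnovers. Let N, the turnover number, be the substrate converted per catalyst charged before the reaction stops. Cedar gives N = 23.3.

*Your reckoning for alder?* It has the same substrate and precatalyst as the cedar run, so if the same N holds, it stops near cedar's conversion. Let e be the excess, (right − left)/(right + left). Cedar's last reading gives e = 26.8%, which I take as my estimate of alder's top and which is less than 80%.

The forecast agrees closely: no, with a top of 26.5%, range 23.5% to 29.5%, on the ground that “death looks tied to turnover”.

The asked flask gives no, with a top of 29.9%.

    free catalyst + left-handed substrate ⇌ catalyst intermediate A (K = 5.00 /M, k = 2.00 /M/s)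
    free catalyst + right-handed substrate ⇌ catalyst intermediate B (K = 7.60 /M, k = 15.0 /M/s)
    partner + catalyst intermediate A → free catalyst + left-handed product (k = 0.0580 /M/s)
    partner + catalyst intermediate B → free catalyst + right-handed product (k = 0.0190 /M/s)
    left-handed product ⇌ right-handed product (k = 0.00180 /s)
    partner + free catalyst → spent catalyst (k = 0.00110 /M/s)
    partner + precatalyst → free catalyst + spent reagent (k = 0.0110 /M/s)

At 12.0 h the asked flask holds left-handed substrate at 14.1% and right-handed at 26.2%, with spent catalyst at 99.6%; that conversion is N = 23.9, against the 23.3 carried from cedar. For the neighbour charged with 0.0020 M of precatalyst, that 23.3 reckons a conversion of 23.3%. That neighbour reaches 31.3% at 12.0 h, more than the reckoning gave, which is N = 31.3, with spent catalyst at 99.7% and a top excess of 12.2%.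

The readings were computed for an exercise; noise was put on by code.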